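With the side chain numbered C1' (ArOCH2) to C8' (lactone carbonyl), the route rests on cutting the γ-butyrolactone at C5'–C6' and O–C8'. This leaves methyl acrylate and a five-carbon β-hydroxy aldehyde (C1'–C5') in which C2' and C3' are already set and the C1' and C2' oxygens are benzyl ethers. One samarium diiodide ketyl–acrylate coupling should form C5'–C6', close the lactone ring and set C5'. It exploits the free tertiary hydroxyl on C3', which lies 1,3 to C5' and anti to the lactone oxygen, as an anchor for trivalent samarium. The C7' methyl group and the coumarin are added afterwards.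

Key step: step 7

Remark: the C2' oxygen is kept as a small benzyl ether, not a silyl ether, on the assumption that it can serve samarium as a further donor in the key step.

Step 1
Reactants: 1 methyl (R)-2,2-dimethyl-1,3-dioxolane-4-carboxylate
Product: 2 methyl (R)-2,3-dihydroxypropanoate
Conditions: p-TsOH·H2O (cat.), MeOH, rt
Reagents that add atoms: none
Why: Acid-catalysed transacetalization to methanol removes the isopropylidene group, while methanol as solvent keeps the methyl ester and the acidic medium cannot enolise the future C2' centre.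

Step 2
Reactants: 2 methyl (R)-2,3-dihydroxypropanoate
Product: 3 methyl (R)-2,3-bis(benzyloxy)propanoate
Conditions: BnOC(=NH)CCl3 (2.5 equiv), TfOH (cat.), CH2Cl2/cyclohexane, 0 °C → rt
Reagents that add atoms: benzyl 2,2,2-trichloroacetimidate, N=C(OCc1ccccc1)C(Cl)(Cl)Cl
Why: Acid-catalysed O-benzylation with the trichloroacetimidate etherifies both hydroxyls without base, so the α-alkoxy ester should neither epimerise nor undergo β-elimination.

Step 3
Reactants: 3 methyl (R)-2,3-bis(benzyloxy)propanoate
Product: 4 (R)-2,3-bis(benzyloxy)-N-methoxy-N-methylpropanamide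
Conditions: MeNHOMe·HCl (1.5 equiv), iPrMgCl (3 equiv), THF, −20 °C
Reagents that add atoms: N,O-dimethylhydroxylamine hydrochloride, CNOC.Cl
Why: Weinreb amide formation by aminolysis of the ester with the chloromagnesium amide made in the flask, the Grignard reagent being consumed by the amine at −20 °C faster than it can attack or enolise the ester.

Step 4
Reactants: 4 (R)-2,3-bis(benzyloxy)-N-methoxy-N-methylpropanamide
Product: 5 (R)-3,4-bis(benzyloxy)butan-2-one
Conditions: MeMgBr (1.3 equiv), THF, −78 → 0 °C; cold aq. NH4Cl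
Reagents that add atoms: methylmagnesium bromide, C[Mg]Br
Why: Weinreb ketone synthesis, in which the magnesium-chelated tetrahedral adduct persists until the cold quench, so that only one methyl group is delivered and the α-benzyloxy ketone is never exposed to the basic reagent.

Step 5
Reactants: 5 (R)-3,4-bis(benzyloxy)butan-2-one; 6 allylmagnesium bromide
Product: 7 (2R,3R)-1,2-bis(benzyloxy)-3-methylhex-5-en-3-ol
Conditions: CH2=CHCH2MgBr (1.0 M in Et2O, 1.3 equiv), CH2Cl2, −78 °C; aq. NH4Cl
Reagents that add atoms: none
Why: Cram-chelate-controlled Grignard addition, in which magnesium bridges the ketone oxygen and the C2' benzyloxy oxygen in the non-coordinating solvent and the allyl group should add to the carbonyl face on the side of the C2' hydrogen, setting C3' as R (C2'–O and C3'–O syn along the C1'–C4' chain).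

Step 6
Reactants: 7 (2R,3R)-1,2-bis(benzyloxy)-3-methylhex-5-en-3-ol
Product: 9 (3R,4R)-4,5-bis(benzyloxy)-3-hydroxy-3-methylpentanal, via ozonide 8 (not isolated)
Conditions: O3, CH2Cl2, −78 °C (Sudan Red 7B end point); PPh3, −78 °C → rt
Reagents that add atoms: ozone, [O-][O+]=O
Why: Ozonolysis with reductive work-up cleaves the terminal alkene under neutral conditions, which should spare the tertiary β-hydroxy aldehyde from dehydration or retro-aldol cleavage, and the indicator stops the ozone before it attacks the benzyl ethers.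

Step 7
Reactants: 9 (3R,4R)-4,5-bis(benzyloxy)-3-hydroxy-3-methylpentanal; 10 methyl acrylate
Product: 12 (S)-5-[(2R,3R)-3,4-bis(benzyloxy)-2-hydroxy-2-methylbutyl]dihydrofuran-2(3H)-one, via hydroxy ester samarium alkoxide 11 (not isolated)
Conditions: SmI2 (0.1 M in THF, 2.5 equiv), methyl acrylate (3 equiv), t-BuOH (2 equiv), THF, −78 °C → rt; aq. NH4Cl
Reagents that add atoms: none
Why: SmI2 transfers one electron to the C5' aldehyde, and the ketyl, held by trivalent samarium that is also bound to the C3' hydroxyl in a six-membered chelate, adds to the β-carbon of methyl acrylate to form C5'–C6'; a second electron and protonation by t-BuOH give ester 11 as its samarium alkoxide. The closest known reaction type is the SmI2-mediated ketyl–olefin coupling of aldehydes with acrylates to γ-lactones, together with its hydroxyl-chelated variant established for β-hydroxy ketones. The lactone ring closes when the C5' alkoxide attacks the ester carbonyl C8' in a 5-exo-trig acyl substitution that expels methoxide and forms O–C8'. The new stereocentre C5' is controlled by the chelate: with the C2' benzyloxy oxygen as a further donor, the C2' branch lies over one face of the ketyl and the acrylate should bond to the opposite face, giving the 1,3-anti (5'S) arrangement. The step needs facial selectivity at C5' and cross-coupling in preference to pinacol dimerisation; the free tertiary hydroxyl secures the first, and the faster reduction of the aldehyde than of the ester, the excess of acrylate and the proton source secure the second.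

Step 8
Reactants: 12 (S)-5-[(2R,3R)-3,4-bis(benzyloxy)-2-hydroxy-2-methylbutyl]dihydrofuran-2(3H)-one
Product: 13 (S)-5-[(2R,3R)-3,4-bis(benzyloxy)-2-methyl-2-(trimethylsilyloxy)butyl]dihydrofuran-2(3H)-one
Conditions: TMSOTf (1.3 equiv), 2,6-lutidine (2 equiv), CH2Cl2, −78 → 0 °C
Reagents that add atoms: trimethylsilyl trifluoromethanesulfonate, C[Si](C)(C)OS(=O)(=O)C(F)(F)F
Why: Silyl ether formation with the silyl triflate caps the hindered tertiary C3' hydroxyl, the only acidic O–H, so that one equivalent of base can later make the lactone enolate cleanly, while the weak hindered base leaves the lactone alone.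

Step 9
Reactants: 13 (S)-5-[(2R,3R)-3,4-bis(benzyloxy)-2-methyl-2-(trimethylsilyloxy)butyl]dihydrofuran-2(3H)-one
Product: 16 (3R,5S)-5-[(2R,3R)-3,4-bis(benzyloxy)-2-hydroxy-2-methylbutyl]-3-methyldihydrofuran-2(3H)-one, via lithium enolate 14 (not isolated), via methylated silyl ether 15 (not isolated)
Conditions: LiN(iPr)2 (LDA, 1.1 equiv), THF, −78 °C; MeI (3 equiv), −78 → −40 °C; then 1 M HCl, THF, 0 °C
Reagents that add atoms: iodomethane, CI
Why: Kinetic alkylation of a γ-substituted γ-butyrolactone enolate, in which iodomethane should approach the planar enolate on the face opposite the C5' substituent and so set C7' as R (methyl trans to the side chain), after which the acidic work-up cleaves the tertiary trimethylsilyl ether.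

Step 10
Reactants: 16 (3R,5S)-5-[(2R,3R)-3,4-bis(benzyloxy)-2-hydroxy-2-methylbutyl]-3-methyldihydrofuran-2(3H)-one
Product: 17 (3R,5S)-3-methyl-5-[(2R,3R)-2,3,4-trihydroxy-2-methylbutyl]dihydrofuran-2(3H)-one
Conditions: H2 (1 atm), 10% Pd/C, EtOH, rt
Reagents that add atoms: none
Why: Catalytic hydrogenolysis removes both benzyl ethers while the lactone and the alcohols are inert, and it is run before the coumarin is present because the coumarin C3–C4 double bond would be reduced.

Step 11
Reactants: 17 (3R,5S)-3-methyl-5-[(2R,3R)-2,3,4-trihydroxy-2-methylbutyl]dihydrofuran-2(3H)-one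
Product: 18 (2R,3R)-2,3-dihydroxy-3-methyl-4-[(2S,4R)-4-methyl-5-oxotetrahydrofuran-2-yl]butyl 4-methylbenzenesulfonate
Conditions: TsCl (1.05 equiv), Bu2SnO (2 mol %), Et3N (1.2 equiv), CH2Cl2, 0 °C → rt
Reagents that add atoms: 4-methylbenzenesulfonyl chloride, Cc1ccc(cc1)S(=O)(=O)Cl
Why: Tin-catalysed regioselective monosulfonylation of a terminal 1,2-diol through its stannylene acetal should tosylate only the primary C1' hydroxyl and leave the secondary C2' and tertiary C3' hydroxyls free.

Step 12
Reactants: 18 (2R,3R)-2,3-dihydroxy-3-methyl-4-[(2S,4R)-4-methyl-5-oxotetrahydrofuran-2-yl]butyl 4-methylbenzenesulfonate; 19 umbelliferone (7-hydroxy-2H-chromen-2-one)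
Product: 20 7-{[(2R,3R)-2,3-dihydroxy-3-methyl-4-[(2S,4R)-4-methyl-5-oxotetrahydrofuran-2-yl]butyl]oxy}-2H-chromen-2-one (CNP0331202.1)
Conditions: K2CO3 (1.5 equiv), umbelliferone (1.5 equiv), DMF, 60 °C
Reagents that add atoms: none
Why: Williamson ether synthesis in which the coumarin 7-phenoxide displaces the primary tosylate at C1' by SN2 without touching a stereocentre, and because the phenol is far more acidic than the alcohols or the lactone α-hydrogen the carbonate base should leave the diol and C7' unchanged.

Compound list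
1 | methyl (R)-2,2-dimethyl-1,3-dioxolane-4-carboxylate | COC(=O)[C@H]1COC(C)(C)O1 | starting material
2 | methyl (R)-2,3-dihydroxypropanoate | COC(=O)[C@H](O)CO | intermediate
3 | methyl (R)-2,3-bis(benzyloxy)propanoate | COC(=O)[C@H](OCc1ccccc1)COCc1ccccc1 | intermediate
4 | (R)-2,3-bis(benzyloxy)-N-methoxy-N-methylpropanamide | CON(C)C(=O)[C@H](OCc1ccccc1)COCc1ccccc1 | intermediate
5 | (R)-3,4-bis(benzyloxy)butan-2-one | CC(=O)[C@H](OCc1ccccc1)COCc1ccccc1 | intermediate
6 | allylmagnesium bromide | C=CC[Mg]Br | starting material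
7 | (2R,3R)-1,2-bis(benzyloxy)-3-methylhex-5-en-3-ol | C=CC[C@@](C)(O)[C@H](OCc1ccccc1)COCc1ccccc1 | intermediate
8 | (2R,3R)-3,4-bis(benzyloxy)-2-methyl-1-(1,2,4-trioxolan-3-yl)butan-2-ol (ozonide, both epimers at the trioxolane carbon) | C1OC(C[C@@](C)(O)[C@H](OCc2ccccc2)COCc2ccccc2)OO1 | intermediate (not isolated)
9 | (3R,4R)-4,5-bis(benzyloxy)-3-hydroxy-3-methylpentanal | O=CC[C@@](C)(O)[C@H](OCc1ccccc1)COCc1ccccc1 | intermediate
10 | methyl acrylate | C=CC(=O)OC | starting material
11 | methyl (4S,6R,7R)-7,8-bis(benzyloxy)-4,6-dihydroxy-6-methyloctanoate (present as its samarium alkoxide, drawn as the free diol) | COC(=O)CC[C@H](O)C[C@@](C)(O)[C@H](OCc1ccccc1)COCc1ccccc1 | intermediate (not isolated)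
12 | (S)-5-[(2R,3R)-3,4-bis(benzyloxy)-2-hydroxy-2-methylbutyl]dihydrofuran-2(3H)-one | O=C1CC[C@@H](C[C@@](C)(O)[C@H](OCc2ccccc2)COCc2ccccc2)O1 | intermediate
13 | (S)-5-[(2R,3R)-3,4-bis(benzyloxy)-2-methyl-2-(trimethylsilyloxy)butyl]dihydrofuran-2(3H)-one | O=C1CC[C@@H](C[C@@](C)(O[Si](C)(C)C)[C@H](OCc2ccccc2)COCc2ccccc2)O1 | intermediate
14 | lithium enolate of 13 (lithium (S)-5-[(2R,3R)-3,4-bis(benzyloxy)-2-methyl-2-(trimethylsilyloxy)butyl]-4,5-dihydrofuran-2-olate) | [Li]OC1=CC[C@@H](C[C@@](C)(O[Si](C)(C)C)[C@H](OCc2ccccc2)COCc2ccccc2)O1 | intermediate (not isolated)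
15 | (3R,5S)-5-[(2R,3R)-3,4-bis(benzyloxy)-2-methyl-2-(trimethylsilyloxy)butyl]-3-methyldihydrofuran-2(3H)-one | C[C@@H]1C[C@@H](C[C@@](C)(O[Si](C)(C)C)[C@H](OCc2ccccc2)COCc2ccccc2)OC1=O | intermediate (not isolated)
16 | (3R,5S)-5-[(2R,3R)-3,4-bis(benzyloxy)-2-hydroxy-2-methylbutyl]-3-methyldihydrofuran-2(3H)-one | C[C@@H]1C[C@@H](C[C@@](C)(O)[C@H](OCc2ccccc2)COCc2ccccc2)OC1=O | intermediate
17 | (3R,5S)-3-methyl-5-[(2R,3R)-2,3,4-trihydroxy-2-methylbutyl]dihydrofuran-2(3H)-one | C[C@@H]1C[C@@H](C[C@@](C)(O)[C@H](O)CO)OC1=O | intermediate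
18 | (2R,3R)-2,3-dihydroxy-3-methyl-4-[(2S,4R)-4-methyl-5-oxotetrahydrofuran-2-yl]butyl 4-methylbenzenesulfonate | C[C@@H]1C[C@@H](C[C@@](C)(O)[C@H](O)COS(=O)(=O)c2ccc(C)cc2)OC1=O | intermediate
19 | umbelliferone (7-hydroxy-2H-chromen-2-one) | Oc1ccc2ccc(=O)oc2c1 | starting material
20 | 7-{[(2R,3R)-2,3-dihydroxy-3-methyl-4-[(2S,4R)-4-methyl-5-oxotetrahydrofuran-2-yl]butyl]oxy}-2H-chromen-2-one (CNP0331202.1) | C[C@@H]1C[C@@H](C[C@@](C)(O)[C@H](O)COc2ccc3ccc(=O)oc3c2)OC1=O | target

Total step count: 12
Longest linear sequence: 12 steps (1 → 20); compounds 6, 10 and 19 enter as purchased partners.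

Steps most likely to fail

1. Step 7. The facial selectivity at the C5' ketyl may be poor or reversed, because an aldehyde ketyl is less encumbered than the ketone ketyls for which chelate control is established and the quaternary C3' places a methyl group on the chelate ring. Pinacol dimerisation of the aldehyde may also compete. Fallback, setting out from aldehyde 9: reagent-controlled Brown allylboration with B-allyldiisopinocampheylborane of the (+)-α-pinene series [(−)-Ipc2B(allyl), Et2O, −78 °C; NaOH, H2O2], which attacks the Si face of the aldehyde, should give (2R,3R,5S)-1,2-bis(benzyloxy)-3-methyloct-7-ene-3,5-diol F1. Hydroboration–oxidation of its terminal alkene (9-BBN, THF; NaOH, H2O2) should give (4S,6R,7R)-7,8-bis(benzyloxy)-6-methyloctane-1,4,6-triol F2. Oxidative lactonisation of the 1,4-diol unit (TEMPO cat., PhI(OAc)2, CH2Cl2) comes back to the route at lactone 12.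

2. Step 5. Chelation control may erode, because allyl Grignard reagents add at rates close to the diffusion limit, so that unchelated ketone can react and give the C3' epimer. Fallback, setting out from ketone 5: vinylmagnesium bromide (CH2=CHMgBr, THF, −78 °C), an ordinary Grignard reagent whose additions to α-benzyloxy ketones follow the chelate model reliably, should give (2R,3R)-1,2-bis(benzyloxy)-3-methylpent-4-en-3-ol F3. Anti-Markovnikov hydroboration–oxidation (9-BBN, THF; NaOH, H2O2) should give (3R,4R)-4,5-bis(benzyloxy)-3-methylpentane-1,3-diol F4. Selective oxidation of the primary alcohol (TEMPO cat., PhI(OAc)2, CH2Cl2) comes back to the route at aldehyde 9.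

3. Step 9. The trans selectivity of the enolate methylation may be insufficient, and proton exchange between product and enolate may lead to double methylation. Fallback, setting out from silyl ether 13: a Mannich reaction of the lithium enolate with Eschenmoser's salt (LDA, THF, −78 °C; CH2=NMe2 iodide) should give (5S)-5-[(2R,3R)-3,4-bis(benzyloxy)-2-methyl-2-(trimethylsilyloxy)butyl]-3-[(dimethylamino)methyl]dihydrofuran-2(3H)-one F5. N-Methylation, elimination and acidic work-up (MeI; DBU; 1 M HCl) should give (S)-5-[(2R,3R)-3,4-bis(benzyloxy)-2-hydroxy-2-methylbutyl]-3-methylenedihydrofuran-2(3H)-one F6. Catalyst-controlled asymmetric hydrogenation of the exocyclic alkene with Ru(OAc)2(BINAP) comes back to the route at lactone 16. The BINAP antipode that delivers hydrogen to the C7' face syn to the side chain is to be found by trying both, and the benzyl ethers are not cleaved by this homogeneous catalyst.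

Further compounds
F1 | step 7 | (2R,3R,5S)-1,2-bis(benzyloxy)-3-methyloct-7-ene-3,5-diol | C=CC[C@H](O)C[C@@](C)(O)[C@H](OCc1ccccc1)COCc1ccccc1
F2 | step 7 | (4S,6R,7R)-7,8-bis(benzyloxy)-6-methyloctane-1,4,6-triol | OCCC[C@H](O)C[C@@](C)(O)[C@H](OCc1ccccc1)COCc1ccccc1
F3 | step 5 | (2R,3R)-1,2-bis(benzyloxy)-3-methylpent-4-en-3-ol | C=C[C@@](C)(O)[C@H](OCc1ccccc1)COCc1ccccc1
F4 | step 5 | (3R,4R)-4,5-bis(benzyloxy)-3-methylpentane-1,3-diol | OCC[C@@](C)(O)[C@H](OCc1ccccc1)COCc1ccccc1
F5 | step 9 | (5S)-5-[(2R,3R)-3,4-bis(benzyloxy)-2-methyl-2-(trimethylsilyloxy)butyl]-3-[(dimethylamino)methyl]dihydrofuran-2(3H)-one (both C3 epimers) | CN(C)CC1C[C@@H](C[C@@](C)(O[Si](C)(C)C)[C@H](OCc2ccccc2)COCc2ccccc2)OC1=O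
F6 | step 9 | (S)-5-[(2R,3R)-3,4-bis(benzyloxy)-2-hydroxy-2-methylbutyl]-3-methylenedihydrofuran-2(3H)-one | C=C1C[C@@H](C[C@@](C)(O)[C@H](OCc2ccccc2)COCc2ccccc2)OC1=O
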